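**Retrosynthetic overview**

1. The C3 ester is made by acylating a 3α-alcohol with (2E,4E,6E)-5-methyldodeca-2,4,6-trienoic acid; the C8 ketone, the Z C7=C11 alkene and the C12 alcohol are then unmasked together from a fused 3-methylfuran (oxygen bridging C8 and C12) by singlet oxygen and aldehyde reduction, and O-9 is desilylated last.
2. Before that, C3–OH comes from a C3–B bond (oxidation with retention), the C6 methylene from a C6 ketone (radical deoxygenation) and C1–C2 from C1=C2 (hydrogenation).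
3. Key disconnection: rings A and B are formed together by an intramolecular Diels–Alder reaction of a (1E,3E)-dienylboronate (C3=C2–C1=C10) with an E tigloyl ketone (C4=C5–C6=O). The enabling feature is that in ring A (C1–C2–C3–C4–C5–C10) the bonds C3–C4 and C5–C10 flank the C4–C5 unit and are spanned by the chain C3–C2–C1–C10; that C5–C10 is also the fusion bond of ring B, so C6–C7–C8–C9 is a ready four-atom tether; that C6 is a CH2 next to quaternary C5 and can carry a temporary activating carbonyl; and that C7, C8, C11, C12 and the C12 oxygen form a latent furan that holds two tether atoms cis and coplanar.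
4. The acyclic precursor has one stereocentre (C9, from a zinc–ProPhenol alkynylation) and is assembled from 3,4-dibromofuran, iodomethane, DMF, a silyl C4 diyne and tiglaldehyde.
5. Ring order: furan (purchased) → rings A and B in one step (step 10) → furan opened at the end (step 21).

Key step: step 10

Conventions: positions are numbered as in eremophilane (ring A = C1–C5 and C10; ring B = C5–C10; C11–C13 on C7; C14 on C5; C15 on C4); β is the face of the C5 methyl group; TBS = tert-butyldimethylsilyl, TMS = trimethylsilyl, Bpin = 4,4,5,5-tetramethyl-1,3,2-dioxaborolan-2-yl.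
Assumption: the (R,R)-enantiomer of the ProPhenol ligand is taken to deliver the (R)-carbinol 10; if the sense of induction is the opposite, the (S,S)-ligand is used in step 4.

**Route**

Step 1
Reactants: 1 3,4-dibromofuran
Product: 3 3-bromo-4-methylfuran, via 4-bromofuran-3-yllithium 2 (not isolated)
Conditions: n-BuLi (1.0 equiv), Et2O, −78 °C; then MeI, −78 → −40 °C
Reagents that add atoms: iodomethane CI
Why: Bromine–lithium exchange of one of the two equivalent C–Br bonds is fast at −78 °C, and the 3-furyllithium is methylated before it can isomerise to an α-lithio species (halogen–metal exchange then alkylation); no stereocentre.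

Step 2
Reactants: 3 3-bromo-4-methylfuran
Product: 5 3-bromo-4-methylfuran-2-carbaldehyde, via (3-bromo-4-methylfuran-2-yl)lithium 4 (not isolated)
Conditions: LiN(i-Pr)2, THF, −78 °C; then DMF; aq. NH4Cl
Reagents that add atoms: N,N-dimethylformamide CN(C)C=O
Why: The amide base removes the α-proton next to bromine, the more acidic of the two α-positions (directed ortho-lithiation), and DMF formylates the furyllithium; the bromine stays as the handle for C6.

Step 3
Reactants: 6 1,4-bis(trimethylsilyl)buta-1,3-diyne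
Product: 8 buta-1,3-diyn-1-yl(trimethyl)silane, via lithium silylbutadiynide 7 (not isolated)
Conditions: MeLi·LiBr (1.0 equiv), Et2O, 23 °C; aq. NH4Cl, 0 °C; used as a solution
Reagents that add atoms: none
Why: Methyllithium attacks one silicon only, because the acetylide formed is protected by its charge against a second attack (selective mono-desilylation), and protonation gives the terminal diyne for direct use.

Step 4
Reactants: 5 3-bromo-4-methylfuran-2-carbaldehyde; 8 buta-1,3-diyn-1-yl(trimethyl)silane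
Product: 10 (R)-1-(3-bromo-4-methylfuran-2-yl)-5-(trimethylsilyl)penta-2,4-diyn-1-ol, via methylzinc silylbutadiynide 9 (not isolated)
Conditions: Me2Zn (3 equiv), (R,R)-2,6-bis[2-(hydroxydiphenylmethyl)pyrrolidin-1-ylmethyl]-4-methylphenol (ProPhenol ligand, 20 mol %), Ph3PO (40 mol %), toluene, 0–4 °C; aq. NH4Cl
Reagents that add atoms: none
Why: Zinc–ProPhenol-catalysed asymmetric alkynylation, a reaction type established for 1,3-diynes and aromatic aldehydes, delivers the alkynyl group to one face of the aldehyde and so sets C9 as R, the only stereocentre carried into the key step.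

Step 5
Reactants: 10 (R)-1-(3-bromo-4-methylfuran-2-yl)-5-(trimethylsilyl)penta-2,4-diyn-1-ol
Product: 12 (R,E)-1-(3-bromo-4-methylfuran-2-yl)-5-(trimethylsilyl)pent-2-en-4-yn-1-ol, via cyclic sodium alkenylaluminate 11 (not isolated)
Conditions: NaAlH2(OCH2CH2OCH3)2 (2.5 equiv), THF, 0 °C; aq. potassium sodium tartrate
Reagents that add atoms: none
Why: The alkoxyaluminate delivers hydride only to the proximal alkyne (trans-hydroalumination of a propargylic alcohol), and protonolysis of the five-membered alkenylaluminate gives the E alkene C10=C1; the silylalkyne and the bromofuran are not touched.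

Step 6
Reactants: 12 (R,E)-1-(3-bromo-4-methylfuran-2-yl)-5-(trimethylsilyl)pent-2-en-4-yn-1-ol
Product: 13 (R,E)-3-bromo-2-[1-(tert-butyldimethylsilyloxy)-5-(trimethylsilyl)pent-2-en-4-yn-1-yl]-4-methylfuran
Conditions: TBSCl, imidazole, DMF, 23 °C
Reagents that add atoms: tert-butyl(chloro)dimethylsilane CC(C)(C)[Si](C)(C)Cl
Why: Standard silyl ether protection of the secondary furyl carbinol gives a base-stable group that survives the organolithium step and later directs the diene face.

Step 7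
Reactants: 13 (R,E)-3-bromo-2-[1-(tert-butyldimethylsilyloxy)-5-(trimethylsilyl)pent-2-en-4-yn-1-yl]-4-methylfuran; 14 (E)-2-methylbut-2-enal (tiglaldehyde)
Product: 16 (E)-1-{2-[(R,E)-1-(tert-butyldimethylsilyloxy)-5-(trimethylsilyl)pent-2-en-4-yn-1-yl]-4-methylfuran-3-yl}-2-methylbut-2-en-1-ol (both C6 epimers), via 3-furyllithium 15 (not isolated)
Conditions: n-BuLi (1.05 equiv), THF, −78 °C, 10 min; then 14, −78 °C; aq. NH4Cl
Reagents that add atoms: none
Why: Bromine–lithium exchange at −78 °C outruns deprotonation and silyl migration from oxygen to carbon, and the 3-furyllithium adds 1,2 to the enal (carbonyl addition); the new C6 carbinol centre forms as a mixture that is erased by the oxidation in step 10.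

Step 8
Reactants: 16 C6 carbinol with silylated enyne
Product: 17 (E)-1-{2-[(R,E)-1-(tert-butyldimethylsilyloxy)pent-2-en-4-yn-1-yl]-4-methylfuran-3-yl}-2-methylbut-2-en-1-ol
Conditions: K2CO3 (0.2 equiv), MeOH, 23 °C
Reagents that add atoms: none
Why: Carbonate-catalysed methanolysis cleaves only the alkynyl C–Si bond (protiodesilylation); the silyl ether and the allylic alcohol are stable under these conditions.

Step 9
Reactants: 17 terminal enyne carbinol
Product: 19 (E)-1-{2-[(R,2E,4E)-1-(tert-butyldimethylsilyloxy)-5-(Bpin)penta-2,4-dien-1-yl]-4-methylfuran-3-yl}-2-methylbut-2-en-1-ol, via O-borylated dienylboronate 18 (not isolated)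
Conditions: pinacolborane (3 equiv), Cp2Zr(H)Cl (10 mol %), Et3N (10 mol %), CH2Cl2, 23 → 40 °C; pH 7 buffer work-up
Reagents that add atoms: pinacolborane CC1(C)OBOC1(C)C
Why: Zirconium-catalysed syn hydroboration of the terminal alkyne places boron at C3 and gives the (1E,3E)-dienylboronate; the first equivalent of borane masks the hydroxyl as a borate that is hydrolysed on work-up, and the trisubstituted alkene does not react.

Step 10
Reactants: 19 dienylboronate carbinol
Product: 21 3α-Bpin-9β-(tert-butyldimethylsilyloxy)furanoeremophil-1-en-6-one (cis-fused; 4β- and 5β-methyl; H-10β), via trienone 20 (not isolated)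
Conditions: MnO2 (20 equiv), toluene, 23 °C; filter (Celite); filtrate diluted to 0.01 M, 2,6-di-tert-butyl-4-methylphenol (5 mol %), 110 °C
Reagents that add atoms: none
Why: MnO2 oxidises only the allylic, furan-activated C6 carbinol, and the tigloyl ketone 20 then undergoes a concerted, suprafacial intramolecular Diels–Alder reaction between the dienylboronate (C3=C2–C1=C10) and the enone alkene (C4=C5), the closest precedents being the thermal cycloadditions of 1,7,9-decatrien-3-ones and of 1-boryl-1,3-dienes. Ring A closes by the [4+2] union itself (bonds C3–C4 and C5–C10), and ring B closes in the same event as a six-membered ring because the tether C6–C7–C8–C9, with C7 and C8 held cis and coplanar by the furan, already joins C5 to C10. The E geometry of the tigloyl unit fixes the cis relation of the C4 and C5 methyl groups, and the E,E geometry of the diene fixes the cis relation of boron at C3 and the tether at C10. The endo position of the C6 carbonyl under the diene gives the cis ring fusion (H-10 cis to the C5 methyl) and puts the C4 methyl trans to boron at C3. The diene face is chosen by the C9 stereocentre: the silyloxy group should stand pseudo-axial, perpendicular to the furan plane, away from the lone pairs of the furan oxygen and out of conjugation with the diene, with the small H-9 eclipsing C10=C1, so that H-10 ends up cis to the C9 oxygen. Regiochemistry is enforced by the tether and is not opposed by the boron substituent (an oxygen donor at C3 would polarise the diene against the enone), so the step needs only endo and facial selectivity; the first rests on the known cis preference of ketone-activated decatrienones and the second on C9 alone, which is the main risk.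

Step 11
Reactants: 21 Diels–Alder adduct
Product: 22 3α-Bpin-9β-(tert-butyldimethylsilyloxy)furanoeremophilan-6-one
Conditions: H2 (1 atm), RhCl(PPh3)3 (5 mol %), benzene–EtOH, 23 °C
Reagents that add atoms: none
Why: Homogeneous rhodium-catalysed hydrogenation reduces the unhindered cis-disubstituted ring alkene C1=C2 and leaves the furan, the aryl ketone, the furfuryl C–O bond and the C–B bond alone; no new stereocentre.

Step 12
Reactants: 22 saturated furyl ketone
Product: 23 3α-Bpin-9β-(tert-butyldimethylsilyloxy)furanoeremophilan-6-ol (C6 configuration not controlled)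
Conditions: NaBH4, MeOH–THF, 0 → 23 °C
Reagents that add atoms: none
Why: Borohydride reduction of the furyl ketone (carbonyl reduction) prepares C6 for deoxygenation; the configuration of the new carbinol does not matter because it is removed in step 14, and the pinacol boronate tolerates NaBH4.

Step 13
Reactants: 23 C6 alcohol
Product: 26 O-(C6) S-methyl xanthate of 23, via sodium alkoxide 24 (not isolated), via sodium xanthate 25 (not isolated)
Conditions: NaH, imidazole (cat.), THF, 0 °C; CS2; then MeI, 0 → 23 °C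
Reagents that add atoms: carbon disulfide S=C=S; iodomethane CI
Why: Xanthate formation (alkoxide, CS2, S-methylation) works on hindered secondary alcohols under cold basic conditions, which avoid ionisation of the furylmethyl position.

Step 14
Reactants: 26 xanthate
Product: 27 3α-Bpin-9β-(tert-butyldimethylsilyloxy)furanoeremophilane
Conditions: Bu3SnH, azobisisobutyronitrile (cat.), toluene, 100 °C
Reagents that add atoms: none
Why: Barton–McCombie deoxygenation: the stannyl radical adds to the thiocarbonyl and fragmentation gives a furan-stabilised C6 radical that takes hydrogen from Bu3SnH; a radical next to quaternary C5 does not rearrange, unlike the cation of an ionic reduction, and the C–B bond and silyl ether are inert.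

Step 15
Reactants: 27 deoxygenated boronate
Product: 28 9β-(tert-butyldimethylsilyloxy)furanoeremophilan-3α-ol
Conditions: H2O2 (30 %), aq. NaOH, THF, 0 → 23 °C
Reagents that add atoms: hydrogen peroxide OO
Why: Alkaline peroxide oxidation of the secondary alkylboronate proceeds by 1,2-migration of carbon from boron to oxygen with retention, so the 3α-hydroxyl inherits the configuration set at C3 in step 10.

Step 16
Reactants: 29 (E)-3-methylpent-2-en-4-yn-1-ol
Product: 31 ethyl (2E,4E)-5-methylhepta-2,4-dien-6-ynoate, via (E)-3-methylpent-2-en-4-ynal 30 (not isolated)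
Conditions: MnO2 (10 equiv), Ph3P=CHCO2Et (1.3 equiv), CH2Cl2, 23 °C
Reagents that add atoms: ethyl (triphenylphosphoranylidene)acetate CCOC(=O)C=P(c1ccccc1)(c1ccccc1)c1ccccc1
Why: Allylic oxidation with in situ Wittig olefination of the sensitive enynal by a stabilised ylide (tandem oxidation–Wittig) gives the 2E enoate and keeps the 4E geometry of the starting alcohol.

Step 17
Reactants: 31 ethyl (2E,4E)-5-methylhepta-2,4-dien-6-ynoate
Product: 33 ethyl (2E,4E,6E)-7-iodo-5-methylhepta-2,4,6-trienoate, via alkenylzirconocene chloride 32 (not isolated)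
Conditions: Cp2Zr(H)Cl (1.2 equiv), THF, 0 → 23 °C; then I2, 0 °C
Reagents that add atoms: iodine II
Why: Syn hydrozirconation puts zirconium on the terminal alkyne carbon and iodinolysis with retention gives the E vinyl iodide (hydrozirconation–iodination); the conjugated ester is tolerated for the short reaction time.

Step 18
Reactants: 33 ethyl (2E,4E,6E)-7-iodo-5-methylhepta-2,4,6-trienoate
Product: 34 ethyl (2E,4E,6E)-5-methyldodeca-2,4,6-trienoate
Conditions: n-C5H11ZnBr (1.5 equiv), Pd(PPh3)4 (5 mol %), THF, 23 °C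
Reagents that add atoms: pentylzinc bromide CCCCC[Zn]Br
Why: Negishi coupling of the vinyl iodide with a primary alkylzinc reagent under zerovalent palladium catalysis proceeds with retention of alkene geometry and tolerates the ester.

Step 19
Reactants: 34 ethyl (2E,4E,6E)-5-methyldodeca-2,4,6-trienoate
Product: 35 (2E,4E,6E)-5-methyldodeca-2,4,6-trienoic acid
Conditions: LiOH·H2O, THF–MeOH–H2O, 23 °C; then 1 M HCl to pH 3
Reagents that add atoms: lithium hydroxide [Li+].[OH-]
Why: Saponification of the ethyl ester at room temperature leaves the all-E triene unchanged.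

Step 20
Reactants: 28 9β-(tert-butyldimethylsilyloxy)furanoeremophilan-3α-ol; 35 (2E,4E,6E)-5-methyldodeca-2,4,6-trienoic acid
Product: 36 9β-(tert-butyldimethylsilyloxy)furanoeremophilan-3α-yl (2E,4E,6E)-5-methyldodeca-2,4,6-trienoate
Conditions: N-(3-dimethylaminopropyl)-N'-ethylcarbodiimide hydrochloride (EDC·HCl), 4-(dimethylamino)pyridine (DMAP), CH2Cl2, 23 °C
Reagents that add atoms: none
Why: Carbodiimide/DMAP (Steglich) esterification of the secondary 3α-alcohol with the all-E acid touches no stereocentre and does not endanger the triene geometry.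

Step 21
Reactants: 36 furan trienoate
Product: 38 Z keto-enal (8,12-dioxo-7(11)-ene) with 9β-silyloxy group and 3α-trienoate, via furan endoperoxide 37 (not isolated)
Conditions: O2, 5,10,15,20-tetraphenylporphyrin (1 mol %), visible light, CH2Cl2, −78 °C; then Me2S, −78 → 0 °C
Reagents that add atoms: oxygen O=O
Why: Singlet oxygen adds [4+2] across the electron-rich trisubstituted furan much faster than to the electron-poor trienoate, and Me2S reduction of the endoperoxide opens it to the cis-enedione (furan photooxygenation), so the tetrasubstituted C7=C11 alkene is formed with the Z geometry dictated by the ring.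

Step 22
Reactants: 38 Z keto-enal
Product: 39 9-O-TBS ether of the target (12-hydroxy-8-oxo-7(11)Z-ene)
Conditions: LiAlH(Ot-Bu)3 (1.1 equiv), THF, −78 °C; aq. potassium sodium tartrate
Reagents that add atoms: none
Why: The bulky hydride reduces the unhindered aldehyde at −78 °C much faster than the hindered tetrasubstituted enone carbonyl or the ester (chemoselective carbonyl reduction), giving the Z γ-hydroxy enone.

Step 23
Reactants: 39 9-O-TBS ether of the target
Product: 40 target, 3α-[(2E,4E,6E)-5-methyldodeca-2,4,6-trienoyloxy]-9β,12-dihydroxyeremophil-7(11)Z-en-8-one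
Conditions: Bu4NF, AcOH (1:1), THF, 0 → 23 °C
Reagents that add atoms: none
Why: Fluoride cleaves the silyl ether under acetic acid buffering (desilylation), which avoids both base-induced α-ketol chemistry at C9 and acid-induced cyclodehydration of the γ-hydroxy enone to a furan.

**Compound list**

1 | 3,4-dibromofuran | Brc1cocc1Br | starting material
2 | 4-bromofuran-3-yllithium | [Li]c1cocc1Br | intermediate
3 | 3-bromo-4-methylfuran | Cc1cocc1Br | intermediate
4 | (3-bromo-4-methylfuran-2-yl)lithium | [Li]c1occ(C)c1Br | intermediate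
5 | 3-bromo-4-methylfuran-2-carbaldehyde | O=Cc1occ(C)c1Br | intermediate
6 | 1,4-bis(trimethylsilyl)buta-1,3-diyne | C[Si](C)(C)C#CC#C[Si](C)(C)C | starting material
7 | lithium 4-(trimethylsilyl)buta-1,3-diyn-1-ide | [Li]C#CC#C[Si](C)(C)C | intermediate
8 | buta-1,3-diyn-1-yl(trimethyl)silane | C#CC#C[Si](C)(C)C | intermediate
9 | methyl[4-(trimethylsilyl)buta-1,3-diyn-1-yl]zinc | C[Zn]C#CC#C[Si](C)(C)C | intermediate
10 | (R)-1-(3-bromo-4-methylfuran-2-yl)-5-(trimethylsilyl)penta-2,4-diyn-1-ol | C[Si](C)(C)C#CC#C[C@@H](O)c1occ(C)c1Br | intermediate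
11 | sodium alkenylaluminate (five-membered ring Al–O9–C9–C10=C1, two 2-methoxyethoxy ligands on Al) | [Na+].COCCO[Al-]1(OCCOC)O[C@@H](c2occ(C)c2Br)C=C1C#C[Si](C)(C)C | intermediate
12 | (R,E)-1-(3-bromo-4-methylfuran-2-yl)-5-(trimethylsilyl)pent-2-en-4-yn-1-ol | C[Si](C)(C)C#C/C=C/[C@@H](O)c1occ(C)c1Br | intermediate
13 | (R,E)-3-bromo-2-[1-(tert-butyldimethylsilyloxy)-5-(trimethylsilyl)pent-2-en-4-yn-1-yl]-4-methylfuran | C[Si](C)(C)C#C/C=C/[C@@H](O[Si](C)(C)C(C)(C)C)c1occ(C)c1Br | intermediate
14 | (E)-2-methylbut-2-enal (tiglaldehyde) | O=C/C(C)=C/C | starting material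
15 | {2-[(R,E)-1-(tert-butyldimethylsilyloxy)-5-(trimethylsilyl)pent-2-en-4-yn-1-yl]-4-methylfuran-3-yl}lithium | C[Si](C)(C)C#C/C=C/[C@@H](O[Si](C)(C)C(C)(C)C)c1occ(C)c1[Li] | intermediate
16 | (E)-1-{2-[(R,E)-1-(tert-butyldimethylsilyloxy)-5-(trimethylsilyl)pent-2-en-4-yn-1-yl]-4-methylfuran-3-yl}-2-methylbut-2-en-1-ol, both C6 epimers | C[Si](C)(C)C#C/C=C/[C@@H](O[Si](C)(C)C(C)(C)C)c1occ(C)c1C(O)/C(C)=C/C | intermediate
17 | (E)-1-{2-[(R,E)-1-(tert-butyldimethylsilyloxy)pent-2-en-4-yn-1-yl]-4-methylfuran-3-yl}-2-methylbut-2-en-1-ol | C#C/C=C/[C@@H](O[Si](C)(C)C(C)(C)C)c1occ(C)c1C(O)/C(C)=C/C | intermediate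
18 | O-Bpin borate of 19 | CC1(C)OB(OC1(C)C)/C=C/C=C/[C@@H](O[Si](C)(C)C(C)(C)C)c2occ(C)c2C(OB3OC(C)(C)C(C)(C)O3)/C(C)=C/C | intermediate
19 | (E)-1-{2-[(R,2E,4E)-1-(tert-butyldimethylsilyloxy)-5-(Bpin)penta-2,4-dien-1-yl]-4-methylfuran-3-yl}-2-methylbut-2-en-1-ol | CC1(C)OB(OC1(C)C)/C=C/C=C/[C@@H](O[Si](C)(C)C(C)(C)C)c2occ(C)c2C(O)/C(C)=C/C | intermediate
20 | (E)-1-{2-[(R,2E,4E)-1-(tert-butyldimethylsilyloxy)-5-(Bpin)penta-2,4-dien-1-yl]-4-methylfuran-3-yl}-2-methylbut-2-en-1-one (trienone) | CC1(C)OB(OC1(C)C)/C=C/C=C/[C@@H](O[Si](C)(C)C(C)(C)C)c2occ(C)c2C(=O)/C(C)=C/C | intermediate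
21 | 3α-Bpin-9β-(tert-butyldimethylsilyloxy)furanoeremophil-1-en-6-one (cis-fused, 4β,5β-dimethyl, H-10β) | CC1(C)OB(OC1(C)C)[C@@H]2C=C[C@@H]3[C@@H](O[Si](C)(C)C(C)(C)C)c4occ(C)c4C(=O)[C@]3(C)[C@H]2C | intermediate
22 | 3α-Bpin-9β-(tert-butyldimethylsilyloxy)furanoeremophilan-6-one | CC1(C)OB(OC1(C)C)[C@@H]2CC[C@@H]3[C@@H](O[Si](C)(C)C(C)(C)C)c4occ(C)c4C(=O)[C@]3(C)[C@H]2C | intermediate
23 | 3α-Bpin-9β-(tert-butyldimethylsilyloxy)furanoeremophilan-6-ol | CC1(C)OB(OC1(C)C)[C@@H]2CC[C@@H]3[C@@H](O[Si](C)(C)C(C)(C)C)c4occ(C)c4C(O)[C@]3(C)[C@H]2C | intermediate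
24 | sodium alkoxide of 23 | CC1(C)OB(OC1(C)C)[C@@H]2CC[C@@H]3[C@@H](O[Si](C)(C)C(C)(C)C)c4occ(C)c4C([O-])[C@]3(C)[C@H]2C.[Na+] | intermediate
25 | sodium O-alkyl dithiocarbonate of 23 | CC1(C)OB(OC1(C)C)[C@@H]2CC[C@@H]3[C@@H](O[Si](C)(C)C(C)(C)C)c4occ(C)c4C(OC(=S)[S-])[C@]3(C)[C@H]2C.[Na+] | intermediate
26 | O-(C6) S-methyl xanthate of 23 | CC1(C)OB(OC1(C)C)[C@@H]2CC[C@@H]3[C@@H](O[Si](C)(C)C(C)(C)C)c4occ(C)c4C(OC(=S)SC)[C@]3(C)[C@H]2C | intermediate
27 | 3α-Bpin-9β-(tert-butyldimethylsilyloxy)furanoeremophilane | CC1(C)OB(OC1(C)C)[C@@H]2CC[C@@H]3[C@@H](O[Si](C)(C)C(C)(C)C)c4occ(C)c4C[C@]3(C)[C@H]2C | intermediate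
28 | 9β-(tert-butyldimethylsilyloxy)furanoeremophilan-3α-ol | O[C@@H]1CC[C@@H]2[C@@H](O[Si](C)(C)C(C)(C)C)c3occ(C)c3C[C@]2(C)[C@H]1C | intermediate
29 | (E)-3-methylpent-2-en-4-yn-1-ol | C#C/C(C)=C/CO | starting material
30 | (E)-3-methylpent-2-en-4-ynal | C#C/C(C)=C/C=O | intermediate
31 | ethyl (2E,4E)-5-methylhepta-2,4-dien-6-ynoate | C#C/C(C)=C/C=C/C(=O)OCC | intermediate
32 | chloro[(1E,3E,5E)-7-ethoxy-3-methyl-7-oxohepta-1,3,5-trien-1-yl]zirconocene | CCOC(=O)/C=C/C=C(C)/C=C/[Zr](Cl)(C1C=CC=C1)C1C=CC=C1 | intermediate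
33 | ethyl (2E,4E,6E)-7-iodo-5-methylhepta-2,4,6-trienoate | CCOC(=O)/C=C/C=C(C)/C=C/I | intermediate
34 | ethyl (2E,4E,6E)-5-methyldodeca-2,4,6-trienoate | CCCCC/C=C/C(C)=C/C=C/C(=O)OCC | intermediate
35 | (2E,4E,6E)-5-methyldodeca-2,4,6-trienoic acid | CCCCC/C=C/C(C)=C/C=C/C(=O)O | intermediate
36 | 9β-(tert-butyldimethylsilyloxy)furanoeremophilan-3α-yl (2E,4E,6E)-5-methyldodeca-2,4,6-trienoate | CCCCC/C=C/C(C)=C/C=C/C(=O)O[C@@H]1CC[C@@H]2[C@@H](O[Si](C)(C)C(C)(C)C)c3occ(C)c3C[C@]2(C)[C@H]1C | intermediate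
37 | 8,12-epidioxy endoperoxide of furan 36 | CCCCC/C=C/C(C)=C/C=C/C(=O)O[C@@H]1CC[C@@H]2[C@@H](O[Si](C)(C)C(C)(C)C)C35OC(OO5)C(C)=C3C[C@]2(C)[C@H]1C | intermediate
38 | 3α-trienoyloxy-9β-(tert-butyldimethylsilyloxy)-8,12-dioxoeremophil-7(11)Z-ene (keto-enal) | CCCCC/C=C/C(C)=C/C=C/C(=O)O[C@@H]1CC[C@@H]2[C@@H](O[Si](C)(C)C(C)(C)C)C(=O)/C(=C(/C)C=O)C[C@]2(C)[C@H]1C | intermediate
39 | 9-O-TBS ether of the target | CCCCC/C=C/C(C)=C/C=C/C(=O)O[C@@H]1CC[C@@H]2[C@@H](O[Si](C)(C)C(C)(C)C)C(=O)/C(=C(/C)CO)C[C@]2(C)[C@H]1C | intermediate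
40 | 3α-[(2E,4E,6E)-5-methyldodeca-2,4,6-trienoyloxy]-9β,12-dihydroxyeremophil-7(11)Z-en-8-one | CCCCC/C=C/C(C)=C/C=C/C(=O)O[C@@H]1CC[C@@H]2[C@@H](O)C(=O)/C(=C(/C)CO)C[C@]2(C)[C@H]1C | target

**Step count**

Total: 23 steps. Longest linear sequence: 18 steps (steps 1, 2, 4–15 and 20–23).

**Steps most likely to fail**

Step 10. The dienophile may add to the other face of the diene, with the C9 silyloxy group pseudo-equatorial to avoid the syn-axial contact with the C5 methyl, or facial selectivity may be low. The fallback runs the cycloaddition in the C9-epimeric series and inverts C9 afterwards; it sets out from 5 and returns at 21.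
- Alkynylation of 5 with 8 using the (S,S)-ligand gives (S)-1-(3-bromo-4-methylfuran-2-yl)-5-(trimethylsilyl)penta-2,4-diyn-1-ol F1.
- NaAlH2(OCH2CH2OCH3)2 reduces it through the mirror-image cyclic alkenylaluminate F2 to the (S,E)-enynol F3, and TBSCl/imidazole gives the (S)-silyl ether F4.
- n-BuLi gives the furyllithium F5, which adds to 14 to give the carbinol F6; K2CO3/MeOH gives the terminal enyne F7.
- Pinacolborane with Cp2Zr(H)Cl gives, through the O-borylated intermediate F8, the (S)-dienylboronate F9.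
- MnO2 then heating gives, through the (S)-trienone F10, the 9α-silyloxy adduct F11, whose ring stereocentres are those of 21.
- Bu4NF/AcOH gives the 9α-alcohol F12; a Mitsunobu reaction (4-nitrobenzoic acid, PPh3, diisopropyl azodicarboxylate) inverts C9 to the 9β-(4-nitrobenzoate) F13; K2CO3/MeOH gives the 9β-alcohol F14, and TBSOTf/2,6-lutidine returns 21.

Step 22. The hydride may add in conjugate fashion to the ene-dicarbonyl, may also reduce the C8 ketone, or the product may cyclise and dehydrate back towards the furan. The fallback reduces both carbonyls and re-oxidises C8 selectively; it sets out from 38 and returns at 40.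
- Luche reduction (NaBH4, CeCl3·7H2O, MeOH, −78 °C) of both carbonyls of 38 gives the Z ene-8,12-diol F15.
- TESCl/imidazole at −40 °C silylates only the primary allylic hydroxyl to give the 12-O-triethylsilyl ether F16.
- Dess–Martin periodinane oxidises the remaining secondary allylic alcohol at C8 to the enone F17.
- Bu4NF/AcOH removes both silyl groups and gives 40.

Step 21. Singlet oxygen or sensitiser may oxidise or isomerise the trienoate in competition with the furan. The fallback unmasks the hydroxy enone before the ester is attached; it sets out from 28 and returns at 40.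
- Photooxygenation of 28 (O2, tetraphenylporphyrin, light, −78 °C) gives the endoperoxide F18, and Me2S gives the keto-enal alcohol F19.
- LiAlH(Ot-Bu)3 at −78 °C gives the 3α,12-diol F20.
- TBSCl/imidazole at −40 °C silylates only the primary C12 hydroxyl to give F21.
- EDC·HCl/DMAP coupling with 35 gives the bis-silyl ether ester F22, and Bu4NF/AcOH gives 40.

Further compounds
F1 | step 10 | (S)-1-(3-bromo-4-methylfuran-2-yl)-5-(trimethylsilyl)penta-2,4-diyn-1-ol | C[Si](C)(C)C#CC#C[C@H](O)c1occ(C)c1Br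
F2 | step 10 | sodium alkenylaluminate, mirror image of 11 | [Na+].COCCO[Al-]1(OCCOC)O[C@H](c2occ(C)c2Br)C=C1C#C[Si](C)(C)C
F3 | step 10 | (S,E)-1-(3-bromo-4-methylfuran-2-yl)-5-(trimethylsilyl)pent-2-en-4-yn-1-ol | C[Si](C)(C)C#C/C=C/[C@H](O)c1occ(C)c1Br
F4 | step 10 | (S,E)-3-bromo-2-[1-(tert-butyldimethylsilyloxy)-5-(trimethylsilyl)pent-2-en-4-yn-1-yl]-4-methylfuran | C[Si](C)(C)C#C/C=C/[C@H](O[Si](C)(C)C(C)(C)C)c1occ(C)c1Br
F5 | step 10 | furan-3-yllithium from F4 | C[Si](C)(C)C#C/C=C/[C@H](O[Si](C)(C)C(C)(C)C)c1occ(C)c1[Li]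
F6 | step 10 | (S)-series C6 carbinol, enantiomeric series of 16 | C[Si](C)(C)C#C/C=C/[C@H](O[Si](C)(C)C(C)(C)C)c1occ(C)c1C(O)/C(C)=C/C
F7 | step 10 | (S)-series terminal enyne, enantiomeric series of 17 | C#C/C=C/[C@H](O[Si](C)(C)C(C)(C)C)c1occ(C)c1C(O)/C(C)=C/C
F8 | step 10 | O-Bpin borate of F9 | CC1(C)OB(OC1(C)C)/C=C/C=C/[C@H](O[Si](C)(C)C(C)(C)C)c2occ(C)c2C(OB3OC(C)(C)C(C)(C)O3)/C(C)=C/C
F9 | step 10 | (S)-dienylboronate carbinol, enantiomeric series of 19 | CC1(C)OB(OC1(C)C)/C=C/C=C/[C@H](O[Si](C)(C)C(C)(C)C)c2occ(C)c2C(O)/C(C)=C/C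
F10 | step 10 | (S)-trienone, enantiomer of 20 | CC1(C)OB(OC1(C)C)/C=C/C=C/[C@H](O[Si](C)(C)C(C)(C)C)c2occ(C)c2C(=O)/C(C)=C/C
F11 | step 10 | 3α-Bpin-9α-(tert-butyldimethylsilyloxy)furanoeremophil-1-en-6-one | CC1(C)OB(OC1(C)C)[C@@H]2C=C[C@@H]3[C@H](O[Si](C)(C)C(C)(C)C)c4occ(C)c4C(=O)[C@]3(C)[C@H]2C
F12 | step 10 | 3α-Bpin-9α-hydroxyfuranoeremophil-1-en-6-one | CC1(C)OB(OC1(C)C)[C@@H]2C=C[C@@H]3[C@H](O)c4occ(C)c4C(=O)[C@]3(C)[C@H]2C
F13 | step 10 | 3α-Bpin-9β-(4-nitrobenzoyloxy)furanoeremophil-1-en-6-one | CC1(C)OB(OC1(C)C)[C@@H]2C=C[C@@H]3[C@@H](OC(=O)c5ccc(cc5)[N+](=O)[O-])c4occ(C)c4C(=O)[C@]3(C)[C@H]2C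
F14 | step 10 | 3α-Bpin-9β-hydroxyfuranoeremophil-1-en-6-one | CC1(C)OB(OC1(C)C)[C@@H]2C=C[C@@H]3[C@@H](O)c4occ(C)c4C(=O)[C@]3(C)[C@H]2C
F15 | step 22 | 3α-trienoyloxy-9β-(tert-butyldimethylsilyloxy)eremophil-7(11)Z-ene-8,12-diol | CCCCC/C=C/C(C)=C/C=C/C(=O)O[C@@H]1CC[C@@H]2[C@@H](O[Si](C)(C)C(C)(C)C)C(O)/C(=C(/C)CO)C[C@]2(C)[C@H]1C
F16 | step 22 | 12-O-triethylsilyl ether of F15 | CCCCC/C=C/C(C)=C/C=C/C(=O)O[C@@H]1CC[C@@H]2[C@@H](O[Si](C)(C)C(C)(C)C)C(O)/C(=C(/C)CO[Si](CC)(CC)CC)C[C@]2(C)[C@H]1C
F17 | step 22 | 9-O-TBS 12-O-triethylsilyl bis-ether of the target | CCCCC/C=C/C(C)=C/C=C/C(=O)O[C@@H]1CC[C@@H]2[C@@H](O[Si](C)(C)C(C)(C)C)C(=O)/C(=C(/C)CO[Si](CC)(CC)CC)C[C@]2(C)[C@H]1C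
F18 | step 21 | 8,12-epidioxy endoperoxide of furan 28 | O[C@@H]1CC[C@@H]2[C@@H](O[Si](C)(C)C(C)(C)C)C35OC(OO5)C(C)=C3C[C@]2(C)[C@H]1C
F19 | step 21 | 3α-hydroxy-9β-(tert-butyldimethylsilyloxy)-8,12-dioxoeremophil-7(11)Z-ene | O[C@@H]1CC[C@@H]2[C@@H](O[Si](C)(C)C(C)(C)C)C(=O)/C(=C(/C)C=O)C[C@]2(C)[C@H]1C
F20 | step 21 | 3α,12-dihydroxy-9β-(tert-butyldimethylsilyloxy)eremophil-7(11)Z-en-8-one | O[C@@H]1CC[C@@H]2[C@@H](O[Si](C)(C)C(C)(C)C)C(=O)/C(=C(/C)CO)C[C@]2(C)[C@H]1C
F21 | step 21 | 12-O-TBS ether of F20 | O[C@@H]1CC[C@@H]2[C@@H](O[Si](C)(C)C(C)(C)C)C(=O)/C(=C(/C)CO[Si](C)(C)C(C)(C)C)C[C@]2(C)[C@H]1C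
F22 | step 21 | 9,12-bis-O-TBS ether of the target | CCCCC/C=C/C(C)=C/C=C/C(=O)O[C@@H]1CC[C@@H]2[C@@H](O[Si](C)(C)C(C)(C)C)C(=O)/C(=C(/C)CO[Si](C)(C)C(C)(C)C)C[C@]2(C)[C@H]1C
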